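Locants used in the text: C1–C6 are the cyclohexene carbons of 13 (C1 bears coumarin A, C2=C3, methyl on C3, two methyls on C5, C6 bears C7); C7 is the carbinol carbon that bears coumarin B. Compound numbers are those of the steps and the compound list.

Assumption: electrophiles attack 5,7-dimethoxycoumarin 1 at C8 (ortho to the 7-methoxy group, para to the 5-methoxy group, next to the unsubstituted ring oxygen) rather than at C6 between the two methoxy groups.

## Analysis of the target

13 consists of two identical 5,7-dimethoxycoumarin units joined through their C8 atoms to a C10 linker. Coumarin A sits directly on C1 of a 3,5,5-trimethylcyclohex-2-ene ring, and coumarin B sits on the exocyclic carbinol carbon C7 bonded to C6. There are three contiguous stereocentres, C1 (S), C6 (R) and C7 (R). The aryl group on C1 and the side chain on C6 are trans on the ring, and C6/C7 have the syn-aldol relationship (zigzag C1–C6–C7–aryl, with C5 and OH on the same side). Both aryl–carbon bonds end at a doubly ortho-substituted aromatic carbon, and C6 is wedged between the quaternary C5, C1 and C7, so every bond around C1/C6/C7 is hindered. The sensitive groups are two coumarin lactones (no organolithium reagents, ester-reducing hydrides or hydroxide), an electron-rich benzylic alcohol that can ionise or fragment, and a trisubstituted alkene that can migrate in strong acid. The carbocycle C1–C6, with its methyl groups on C3 and C5 and the C2=C3 double bond, is the intact carbon skeleton of 4, with the carbonyl at C1 and the alpha-prime carbon at C6. The problem is therefore not ring construction but attaching two bulky, identical arenes at C1 and C7 with absolute control of three centres, with no free phenol to bind a catalyst.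

## Retrosynthetic reasoning

13 from 12. The O7 acetyl group is removed last. It is carried through the key step because a free or silylated O7 would drive a Grob-type cleavage of C6–C7 in cation 11, whereas an acyl oxygen does not, and because the acetyl carbonyl can bridge to C1 and reinforce the facial bias.

12 from 10 and 1 (key disconnection). The C1–C8 bond to coumarin A is cut. C1 is allylic, so the electrophile is the ring allyl cation 11, released from the C1 ester of 10, and the nucleophile is the unfunctionalised C8–H of 1. Neither partner needs a halide, boron group or directing group, and the most hindered bond of 13 is made by a strongly driven cation–arene combination of the kind used for aryl–terpene couplings of the cannabinoid class. The forward reaction has to ionise C1–O and not C7–O, add the arene at C1 and not at C3, add it trans to the C6 side chain, and use C8 of 1.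

10 from 9 from 8. These are functional-group steps. The C1 carbonyl of 8 is the source of the C1 leaving group, by 1,2-reduction and acetylation. The configuration of the C1 carbinol is erased in 11 and needs no control.

8 from 6 and 3. The C6–C7 bond is cut. C6 is the alpha-prime carbon of the enone of 4, and an aldol union with aldehyde 3 sets C6 and C7 together and brings in coumarin B intact. The target needs the syn (6R,7R) adduct. A cyclic enolate is E-configured and gives the anti adduct through a closed transition state, so an open-transition-state Lewis acid aldol of silyl dienol ether 6 is chosen. In that transition state the aryl group of 3 avoids the quaternary C5, and a chiral Lewis acid selects the aldehyde face.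

6 from 4 and 3 from 1. Kinetic deprotonation of 4 at C6 (via 5) and silylation give 6; formylation of 1 at C8 (via 2) gives 3. Both coumarin units thus come from the same commercial arene 1 and the whole carbocycle from 4. No ring is built.

## Alternatives that were turned down

Alternative 1: The textbook, biomimetic cut of C1–C6 and C4–C5 is a Diels–Alder reaction of diene A1 with enone A2, giving ketone A3, followed by hydride reduction to 13.
- A2 is a beta,beta-dimethyl enone whose carbonyl is twisted out of conjugation by the doubly ortho-substituted aryl group, and the C4–C5 bond must create a quaternary centre; it is a poor dienophile.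
- A1 is prone to polymerisation.
- The endo mode gives the cis adduct, so the trans ring needs exo addition or later epimerisation.
- A2 has no two-point binding site (no free ortho phenol) for a chiral Lewis acid, so absolute control rests on an unsecured cycloaddition.
- A1 and A2 each need several steps from 1, and C7 still has to be set afterwards.

Alternative 2: The C1–C6 bond alone is cut by an Ireland–Claisen ring contraction of the silyl ketene acetal of lactone A4 to acid A5.
- The boat transition state enforced by the ring gives the cis acid from the E-alkene, and the Z-alkene would push the aryl group against the C5 methyls.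
- A4 needs an enantioenriched tertiary allylic ester, which is hard to make catalytically and ionises easily (tertiary, allylic, conjugated to an electron-rich arene).
- The amide base meets two lactones.
- After the rearrangement the carboxyl group of A5 must still be turned into the C7 carbinol with coumarin B, by aryl-metal chemistry that the lactone tolerates poorly.
- The route would exceed twelve steps.

Alternative 3: C2=C3 is cut by ring-closing metathesis and C1–C6 by iridium-catalysed branched allylic alkylation of carbonate A6 with the enolate of ketone A7, giving diene A8, then A3, then reduction.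
- Doubly ortho-substituted cinnamyl-type electrophiles react slowly and lose branched selectivity.
- The enolate carbon is neopentylic.
- The C6 configuration would rest on an enolate that can equilibrate.
- A6 and A7 each need multi-step preparation, and the ring, already available as 4, would be built from scratch.

Key step: step 6

## Steps

Step 1
Reactants: 1 5,7-dimethoxy-2H-chromen-2-one
Product: 3 5,7-dimethoxy-2-oxo-2H-chromene-8-carbaldehyde, via iminium chloride 2 (not isolated)
Conditions: POCl3, DMF, ClCH2CH2Cl, 0 → 70 °C; then aq. NaOAc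
Reagents that add atoms: N,N-dimethylformamide CN(C)C=O; water O
Why: Vilsmeier–Haack formylation; C8 is activated by both methoxy groups and is less shielded than C6, and the lactone survives the non-nucleophilic conditions.

Step 2
Reactants: 4 3,5,5-trimethylcyclohex-2-en-1-one
Product: 6 trimethyl[(3,3,5-trimethylcyclohexa-1,5-dien-1-yl)oxy]silane, via lithium dienolate 5 (not isolated)
Conditions: LiN(iPr)2, THF, −78 °C; Me3SiCl, −78 → 0 °C
Reagents that add atoms: chlorotrimethylsilane C[Si](C)(C)Cl
Why: Kinetic deprotonation of the enone at the alpha-prime carbon C6 gives the cross-conjugated dienolate, which is O-silylated; a standard kinetic silyl enol ether formation.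

Step 3
Reactants: 6 trimethyl[(3,3,5-trimethylcyclohexa-1,5-dien-1-yl)oxy]silane; 3 5,7-dimethoxy-2-oxo-2H-chromene-8-carbaldehyde
Product: 8 8-{(R)-hydroxy[(1R)-4,6,6-trimethyl-2-oxocyclohex-3-en-1-yl]methyl}-5,7-dimethoxy-2H-chromen-2-one, via silyl ether 7 (not isolated)
Conditions: (acyloxy)borane from (2R,3R)-2-O-(2,6-diisopropoxybenzoyl)tartaric acid and BH3·THF (20 mol %), EtCN/CH2Cl2, −78 °C; then 10% aq. citric acid, MeOH, 0 °C
Reagents that add atoms: none
Why: Catalytic enantioselective Mukaiyama aldol addition through an open, extended transition state, which is syn-selective whatever the enol geometry; here the aryl group of 3 avoids the quaternary C5, so C6 and C7 are set together as (6R,7R). The catalyst enantiomer is the one expected to expose the Re face of the aldehyde; should the opposite sense be found, the (2S,3S) catalyst is used.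

Step 4
Reactants: 8 8-{(R)-hydroxy[(1R)-4,6,6-trimethyl-2-oxocyclohex-3-en-1-yl]methyl}-5,7-dimethoxy-2H-chromen-2-one
Product: 9 8-{(R)-hydroxy[(1S,2R)-2-hydroxy-4,6,6-trimethylcyclohex-3-en-1-yl]methyl}-5,7-dimethoxy-2H-chromen-2-one
Conditions: NaBH4, CeCl3·7H2O, MeOH, −78 → −40 °C
Reagents that add atoms: none
Why: Luche 1,2-reduction of the enone, which leaves both lactones untouched at low temperature; hydride should enter anti to the C6 side chain and the axial C5 methyl to give mainly the 1,6-cis alcohol drawn. The C1 epimer is equally usable because C1 is planarised in step 6.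

Step 5
Reactants: 9 8-{(R)-hydroxy[(1S,2R)-2-hydroxy-4,6,6-trimethylcyclohex-3-en-1-yl]methyl}-5,7-dimethoxy-2H-chromen-2-one
Product: 10 (1R,6S)-6-[(R)-(acetyloxy)(5,7-dimethoxy-2-oxo-2H-chromen-8-yl)methyl]-3,5,5-trimethylcyclohex-2-en-1-yl acetate
Conditions: Ac2O, Et3N, 4-(dimethylamino)pyridine (cat.), CH2Cl2, 0 → 35 °C
Reagents that add atoms: acetic anhydride CC(=O)OC(C)=O
Why: Nucleophile-catalysed acylation of both hydroxyl groups; the C1 acetate becomes the leaving group and the O7 acetate protects C7 in the key step. With no ketone left, beta-elimination of the O7 acetate is impossible.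

Step 6
Reactants: 10 (1R,6S)-6-[(R)-(acetyloxy)(5,7-dimethoxy-2-oxo-2H-chromen-8-yl)methyl]-3,5,5-trimethylcyclohex-2-en-1-yl acetate; 1 5,7-dimethoxy-2H-chromen-2-one
Product: 12 (R)-(5,7-dimethoxy-2-oxo-2H-chromen-8-yl)[(1R,2S)-2-(5,7-dimethoxy-2-oxo-2H-chromen-8-yl)-4,6,6-trimethylcyclohex-3-en-1-yl]methyl acetate, via allyl cation 11 (not isolated)
Conditions: 1 (3 equiv), BF3·OEt2 (0.3 equiv), CH2Cl2/(CF3)2CHOH 4:1, −30 → 0 °C
Reagents that add atoms: none
Why: This is a Friedel–Crafts allylation of an electron-rich arene by a cyclohexenyl cation, the reaction type of cannabinoid-class aryl–terpene couplings. Lewis-acid-assisted loss of the allylic C1 acetate gives cation 11 (delocalised over C1–C3), in equilibrium with the cis-fused 1,3-dioxan-2-ylium ion formed when the O7 acetyl oxygen closes on C1. No ring is closed; the step forms the C1–C8 bond to coumarin A and sets C1. C1 is controlled by the resident C6 centre: the side chain and the bridging acetoxonium oxygen block the cis face, so 1 adds trans and (6R) gives (1S). In the cation, attack at the secondary C1 leaves the trisubstituted C2=C3 alkene, whereas attack at C3 would create a quaternary centre next to a doubly ortho-substituted arene and is reversible. In 1, C8 is activated by both methoxy groups and is less shielded than C6. The ring allyl cation should form more readily than the C7 benzylic cation, whose planarisation is opposed by two ortho substituents and the branched C6, and the O7 acetyl group shuts down Grob-type C6–C7 cleavage of 11. Excess 1 and low temperature favour capture of 11 over loss of the C6 proton.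

Step 7
Reactants: 12 (R)-(5,7-dimethoxy-2-oxo-2H-chromen-8-yl)[(1R,2S)-2-(5,7-dimethoxy-2-oxo-2H-chromen-8-yl)-4,6,6-trimethylcyclohex-3-en-1-yl]methyl acetate
Product: 13 8-[(1S,6R)-6-[(R)-(5,7-dimethoxy-2-oxo-2H-chromen-8-yl)(hydroxy)methyl]-3,5,5-trimethylcyclohex-2-en-1-yl]-5,7-dimethoxy-2H-chromen-2-one
Conditions: K2CO3 (0.5 equiv), MeOH, 25 °C; then AcOH to pH 5
Reagents that add atoms: none
Why: Base-catalysed transesterification of the acetate; any lactone opened by methoxide keeps its Z geometry and recloses on acidification, and no stereocentre is epimerisable under these conditions.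

## Compound list

1 | 5,7-dimethoxy-2H-chromen-2-one (5,7-dimethoxycoumarin) | COc1cc(OC)c2ccc(=O)oc2c1 | starting material
2 | N-[(5,7-dimethoxy-2-oxo-2H-chromen-8-yl)methylidene]-N-methylmethanaminium chloride | COc1cc(OC)c2ccc(=O)oc2c1C=[N+](C)C.[Cl-] | intermediate
3 | 5,7-dimethoxy-2-oxo-2H-chromene-8-carbaldehyde | COc1cc(OC)c2ccc(=O)oc2c1C=O | intermediate
4 | 3,5,5-trimethylcyclohex-2-en-1-one (isophorone) | CC1=CC(=O)CC(C)(C)C1 | starting material
5 | lithium 3,3,5-trimethylcyclohexa-1,5-dien-1-olate | [Li+].CC1=CC([O-])=CC(C)(C)C1 | intermediate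
6 | trimethyl[(3,3,5-trimethylcyclohexa-1,5-dien-1-yl)oxy]silane | CC1=CC(O[Si](C)(C)C)=CC(C)(C)C1 | intermediate
7 | 8-{(R)-[(1R)-4,6,6-trimethyl-2-oxocyclohex-3-en-1-yl][(trimethylsilyl)oxy]methyl}-5,7-dimethoxy-2H-chromen-2-one | O=C1C=C(C)CC(C)(C)[C@@H]1[C@@H](O[Si](C)(C)C)c1c(OC)cc(OC)c2ccc(=O)oc12 | intermediate
8 | 8-{(R)-hydroxy[(1R)-4,6,6-trimethyl-2-oxocyclohex-3-en-1-yl]methyl}-5,7-dimethoxy-2H-chromen-2-one | O=C1C=C(C)CC(C)(C)[C@@H]1[C@@H](O)c1c(OC)cc(OC)c2ccc(=O)oc12 | intermediate
9 | 8-{(R)-hydroxy[(1S,2R)-2-hydroxy-4,6,6-trimethylcyclohex-3-en-1-yl]methyl}-5,7-dimethoxy-2H-chromen-2-one | O[C@@H]1C=C(C)CC(C)(C)[C@@H]1[C@@H](O)c1c(OC)cc(OC)c2ccc(=O)oc12 | intermediate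
10 | (1R,6S)-6-[(R)-(acetyloxy)(5,7-dimethoxy-2-oxo-2H-chromen-8-yl)methyl]-3,5,5-trimethylcyclohex-2-en-1-yl acetate | CC(=O)O[C@@H]1C=C(C)CC(C)(C)[C@@H]1[C@@H](OC(C)=O)c1c(OC)cc(OC)c2ccc(=O)oc12 | intermediate
11 | (R)-(5,7-dimethoxy-2-oxo-2H-chromen-8-yl)[(1R)-4,6,6-trimethylcyclohex-3-en-2-ylium-1-yl]methyl acetate (allyl cation, charge shared by C1 and C3) | [CH+]1C=C(C)CC(C)(C)[C@@H]1[C@@H](OC(C)=O)c1c(OC)cc(OC)c2ccc(=O)oc12 | intermediate
12 | (R)-(5,7-dimethoxy-2-oxo-2H-chromen-8-yl)[(1R,2S)-2-(5,7-dimethoxy-2-oxo-2H-chromen-8-yl)-4,6,6-trimethylcyclohex-3-en-1-yl]methyl acetate | COc1cc(OC)c2ccc(=O)oc2c1[C@H]1C=C(C)CC(C)(C)[C@@H]1[C@@H](OC(C)=O)c1c(OC)cc(OC)c2ccc(=O)oc12 | intermediate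
13 | 8-[(1S,6R)-6-[(R)-(5,7-dimethoxy-2-oxo-2H-chromen-8-yl)(hydroxy)methyl]-3,5,5-trimethylcyclohex-2-en-1-yl]-5,7-dimethoxy-2H-chromen-2-one | COc1cc(OC)c2ccc(=O)oc2c1[C@H]1C=C(C)CC(C)(C)[C@@H]1[C@@H](O)c1c(OC)cc(OC)c2ccc(=O)oc12 | target

## Step count and least certain steps

Total: 7 steps. Longest linear sequence: 6 steps (4 → 6 → 8 → 9 → 10 → 12 → 13; the branch 1 → 3 joins at step 3 and is equally 6 steps to 13).

**Step 6 (key step).** Three processes may compete with the intended one: ionisation at the benzylic C7–O bond; loss of the C6 proton from 11, which on re-protonation would erode the C6 configuration; and binding of the Lewis acid by the coumarin carbonyl groups, which slows ionisation and deactivates 1. Attack at C6 of 1 instead of C8 is a lesser risk. The fallback avoids a free cation and fixes the arene position. It sets out from 10 (the arene partner from 1) and returns at 12. Iodination of 1 (N-iodosuccinimide, cat. CF3CO2H, MeCN) gives 8-iodo-5,7-dimethoxy-2H-chromen-2-one F1. Miyaura borylation (bis(pinacolato)diboron, PdCl2(dppf), KOAc, dioxane, 80 °C) gives 5,7-dimethoxy-8-(4,4,5,5-tetramethyl-1,3,2-dioxaborolan-2-yl)-2H-chromen-2-one F2. Allyl–aryl Suzuki–Miyaura coupling of 10 with F2 (Pd2(dba)3, PPh3, K3PO4, THF/H2O, 50 °C) should then give 12: zerovalent palladium displaces the cis C1 acetate with inversion, and the aryl group is delivered from the metal to the less substituted allyl terminus C1, trans to the side chain. This requires the 1,6-cis acetate, the epimer drawn for 10.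

**Step 3.** The aldehyde is electron-rich and doubly ortho-substituted, so catalyst turnover may be slow and an uncatalysed or silyl-cation-catalysed background addition may erode enantioselectivity; a competing closed transition state would lower the syn ratio. The fallback sets out from 6 and 3 and returns at 8. A stoichiometric BF3·OEt2-promoted Mukaiyama addition (CH2Cl2, −78 °C) gives the syn adduct as a racemate through the same open transition state, that is 8 together with its enantiomer 8-{(S)-hydroxy[(1S)-4,6,6-trimethyl-2-oxocyclohex-3-en-1-yl]methyl}-5,7-dimethoxy-2H-chromen-2-one F3. The racemate is resolved by preparative chromatography on a chiral stationary phase.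

**Step 5.** Acylation of the hindered O7 hydroxyl may stop at the C1 monoacetate, and a free O7–H in step 6 would open the fragmentation channel. The fallback sets out from 9 and returns at 12. Trimethyl orthoacetate with pyridinium p-toluenesulfonate (CH2Cl2, 25 °C) ties both hydroxyl groups into the cyclic orthoester (4R,4aS,8aR)-4-(5,7-dimethoxy-2-oxo-2H-chromen-8-yl)-2-methoxy-2,5,5,7-tetramethyl-4a,5,6,8a-tetrahydro-4H-1,3-benzodioxine F4, without an acylation at the hindered oxygen. Treatment of F4 with Me3SiOTf (cat.) and 1 (CH2Cl2, −30 °C) expels methoxide to give the same dioxan-2-ylium ion as in step 6, which 1 opens at C1 to give 12 directly.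

**Step 1.** The chloroiminium ion is a weak electrophile and the third ring oxygen of 1 is acylated, so conversion may stall. The fallback sets out from 1 and returns at 3. Blanc chloromethylation (paraformaldehyde, HCl, AcOH, 50 °C) with the more reactive hydroxymethyl cation gives 8-(chloromethyl)-5,7-dimethoxy-2H-chromen-2-one F5. Kornblum oxidation (DMSO, NaHCO3, 100 °C) converts F5 into 3.

## Further compounds

F1 | step 6 | 8-iodo-5,7-dimethoxy-2H-chromen-2-one | COc1cc(OC)c2ccc(=O)oc2c1I
F2 | step 6 | 5,7-dimethoxy-8-(4,4,5,5-tetramethyl-1,3,2-dioxaborolan-2-yl)-2H-chromen-2-one | COc1cc(OC)c2ccc(=O)oc2c1B1OC(C)(C)C(C)(C)O1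
F3 | step 3 | 8-{(S)-hydroxy[(1S)-4,6,6-trimethyl-2-oxocyclohex-3-en-1-yl]methyl}-5,7-dimethoxy-2H-chromen-2-one | O=C1C=C(C)CC(C)(C)[C@H]1[C@H](O)c1c(OC)cc(OC)c2ccc(=O)oc12
F4 | step 5 | (4R,4aS,8aR)-4-(5,7-dimethoxy-2-oxo-2H-chromen-8-yl)-2-methoxy-2,5,5,7-tetramethyl-4a,5,6,8a-tetrahydro-4H-1,3-benzodioxine (epimers at C2) | COC3(C)O[C@@H]4C=C(C)CC(C)(C)[C@@H]4[C@H](c1c(OC)cc(OC)c2ccc(=O)oc12)O3
F5 | step 1 | 8-(chloromethyl)-5,7-dimethoxy-2H-chromen-2-one | COc1cc(OC)c2ccc(=O)oc2c1CCl
A1 | alternative 1 | 5,7-dimethoxy-8-[(1E)-3-methylbuta-1,3-dien-1-yl]-2H-chromen-2-one | COc1cc(OC)c2ccc(=O)oc2c1/C=C/C(C)=C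
A2 | alternative 1 | 5,7-dimethoxy-8-(3-methylbut-2-enoyl)-2H-chromen-2-one | COc1cc(OC)c2ccc(=O)oc2c1C(=O)C=C(C)C
A3 | alternative 1 | 8-[(1S,6R)-6-(5,7-dimethoxy-2-oxo-2H-chromene-8-carbonyl)-3,5,5-trimethylcyclohex-2-en-1-yl]-5,7-dimethoxy-2H-chromen-2-one | COc1cc(OC)c2ccc(=O)oc2c1[C@H]1C=C(C)CC(C)(C)[C@@H]1C(=O)c1c(OC)cc(OC)c2ccc(=O)oc12
A4 | alternative 2 | (6S)-6-[(E)-2-(5,7-dimethoxy-2-oxo-2H-chromen-8-yl)ethenyl]-4,4,6-trimethyloxan-2-one | O=C1CC(C)(C)C[C@@](C)(/C=C/c2c(OC)cc(OC)c3ccc(=O)oc23)O1
A5 | alternative 2 | (1S,2S)-2-(5,7-dimethoxy-2-oxo-2H-chromen-8-yl)-4,6,6-trimethylcyclohex-3-ene-1-carboxylic acid | COc1cc(OC)c2ccc(=O)oc2c1[C@H]1C=C(C)CC(C)(C)[C@H]1C(O)=O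
A6 | alternative 3 | (2E)-3-(5,7-dimethoxy-2-oxo-2H-chromen-8-yl)prop-2-en-1-yl methyl carbonate | COC(=O)OC/C=C/c1c(OC)cc(OC)c2ccc(=O)oc12
A7 | alternative 3 | 1-(5,7-dimethoxy-2-oxo-2H-chromen-8-yl)-3,3,5-trimethylhex-5-en-1-one | CC(=C)CC(C)(C)CC(=O)c1c(OC)cc(OC)c2ccc(=O)oc12
A8 | alternative 3 | (2R)-1-(5,7-dimethoxy-2-oxo-2H-chromen-8-yl)-2-[(1S)-1-(5,7-dimethoxy-2-oxo-2H-chromen-8-yl)prop-2-en-1-yl]-3,3,5-trimethylhex-5-en-1-one | COc1cc(OC)c2ccc(=O)oc2c1[C@@H](C=C)[C@@H](C(=O)c1c(OC)cc(OC)c2ccc(=O)oc12)C(C)(C)CC(C)=C
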